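(The numbers of this flask were set for the occasion; the run is a simulation.)

If you want to know where this flask stops, two colleagues at the blackboard will begin with two different questions.

starting material 0.095 M; reagent 0.105 M; free catalyst 0.27 mM; time 2.5 d

    catalyst intermediate C → free catalyst + product (k1 = 15 min⁻¹)
    reagent + catalyst intermediate B → catalyst intermediate C (k2 = 570 M⁻¹ min⁻¹)
    catalyst intermediate A + catalyst intermediate A ⇌ resting dimer (K3 = 2000 M⁻¹, k3 = 270 M⁻¹ min⁻¹)
    catalyst intermediate A ⇌ catalyst intermediate B (K4 = 0.89, k4 = 19 min⁻¹)
    starting material + free catalyst ⇌ catalyst intermediate A (K5 = 17 M⁻¹, k5 = 38 M⁻¹ min⁻¹)

* why nothing more happens at 2.5 d, or that something still does (the reagent has run out first / no working catalyst is left / all of the starting material has reacted / it is still moving / forward and back rates have come level)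
* part of the starting material gone at 2.5 d
* the product standing at 2.5 d, as a percentage of the starting material charged

- percent here means starting material units held: one resting dimer counts as two
- two of one species on the left: rate k times its square, two consumed each time
- the reaction counts as stopped when no species that holds the starting material changes by six tenths of a point or more over the second half of the time
- run time (flask): 2.5 d

The first colleague counts. Each turn of the round takes one starting material and one reagent, gives one product and returns the catalyst. So she writes down the charge ratio, reagent charged per starting material charged, 1.11. Her rule, for a flask given time to finish, is that the product share at the stop is the smaller of that ratio and the whole charge: 100%, with conversion 100%. Starting material is then the limiting reagent, and 9.52% of the reagent charge stays over.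

The second colleague watches the clock. Each catalyst unit must turn 352 times, and he expects a stall short of her count. With the whole catalyst free and held at its charge, starting material has a half-life of 1.1 h by the forward rate of its binding step alone. But if binding and the change of catalyst intermediate A into catalyst intermediate B stand balanced at the start, the free share is 0.247. The resting dimer then holds a further 0.430 of what catalyst intermediate A holds, which brings the free share to 0.211.

I take his pessimism and divide: as an estimate on his view, the half-life comes to 5.35 h, which is shorter than the run, and the run holds 11.2 of them. With half the charge of starting material left, the same balance without the dimer gives a free share of 0.396, larger than the 0.247 at the start, so on this estimate the comparison drifts in the count's favour. I side with her.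

The forecast reads all of the starting material has reacted, conversion 100% and product 100%, since “The reagent is in excess, the product-forming steps are irreversible”. The simulation gives all of the starting material has reacted, conversion 100% and product 100%.

The clock has its region in early readings: at 0.250 d this flask holds product 91.2% and starting material 8.78%. By 1.25 d the reagent stands at 9.52%, as the count's 9.52% has it. Left until 25.0 d, this flask still shows product 100% and reagent 9.52%, so it has come to rest. In the neighbour with more starting material the charge ratio is 0.276, and at 2.50 d that flask holds reagent 0% and product 27.6%.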